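**Retrosynthetic overview**

- Ring A is the benzo ring of the dihydrobenzofuran, ring B the 2,6-dimethoxyphenyl ether ring, ring C the guaiacyl ring; C7'/C8' are benzofuran C2/C3 and C7''/C8''/C9'' the glycerol chain.
- Last operation: one hydride treatment with acidic work-up releases both CH2OH groups (two N-acyl auxiliaries), the ring C phenol (acetate) and the ring A aldehyde (dioxolane).
- Glycerol chain: C7''–C8'' by an auxiliary-controlled syn glycolate aldol onto vanillin acetate, then Mitsunobu inversion at C7'' (threo to erythro); C8''–O by alkylation of the ring B phenol.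
- The only ring, the dihydrobenzofuran, is formed early in one operation: phenoxyl-radical C8'–C5 hetero-coupling of a sinapoyl sultam with vanillin ethylene acetal, then intramolecular quinone methide trapping (O–C7'), as in plant phenylcoumaran formation. The sultam sets both ring stereocentres.
- Building blocks: syringaldehyde, vanillin (used twice), camphorsultam, bromoacetyl bromide, a chloroacetyl oxazolidinone.

Assumption: in the Ag2O coupling of step 4, the (2R)-bornane-10,2-sultam (C=O anti to SO2, s-cis) is taken to direct bond formation at C8' to the Re face, which gives the (2R,3R) ring; if the sense proves opposite, the equally available (2S)-sultam is used and nothing else changes.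

**Route**

Step 1
Reactants: 1 (2R)-bornane-10,2-sultam; 2 bromoacetyl bromide
Product: 5 N-(diethylphosphonoacetyl)-(2R)-bornane-10,2-sultam, via sodium sultamide 3 (not isolated), via N-bromoacetyl sultam 4 (not isolated)
Conditions: NaH (1.05 equiv), toluene, 0 °C to rt; 2 (1.1 equiv), 0 °C to rt; filter, concentrate; P(OEt)3 (1.5 equiv), 110 °C
Reagents that add atoms: triethyl phosphite, CCOP(OCC)OCC
Why: N-acylation of the sultam anion followed by a Michaelis–Arbuzov reaction of the α-bromo imide gives the olefination reagent; no stereocentre is formed.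

Step 2
Reactants: 5 N-(diethylphosphonoacetyl)-(2R)-bornane-10,2-sultam; 6 syringaldehyde
Product: 7 N-[(E)-sinapoyl]-(2R)-bornane-10,2-sultam
Conditions: LiCl (3 equiv), DBU (2.5 equiv), MeCN, rt to 40 °C
Reagents that add atoms: none
Why: Horner–Wadsworth–Emmons olefination under Masamune–Roush conditions gives the E-enoyl sultam, the extra base carrying the free phenol as its phenoxide, which only slows the addition.

Step 3
Reactants: 8 vanillin
Product: 9 4-(1,3-dioxolan-2-yl)-2-methoxyphenol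
Conditions: ethylene glycol (3 equiv), TsOH·H2O (2 mol%), toluene, reflux, Dean–Stark; NaHCO3 wash
Reagents that add atoms: ethylene glycol, OCCO
Why: acid-catalysed acetalisation with azeotropic water removal masks the aldehyde against the later boron enolate and hydride steps and makes the phenol electron-rich enough to be oxidised alongside 7.

Step 4
Reactants: 7 N-[(E)-sinapoyl]-(2R)-bornane-10,2-sultam; 9 4-(1,3-dioxolan-2-yl)-2-methoxyphenol
Product: 11 (2R,3R)-trans-2-(4-hydroxy-3,5-dimethoxyphenyl)-5-(1,3-dioxolan-2-yl)-7-methoxy-2,3-dihydrobenzofuran-3-carbonyl sultam, via quinone methide 10 (not isolated)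
Conditions: 9 (4 equiv), Ag2O (2.2 equiv), CH2Cl2/acetone 4:1, rt, dark; 7 added over 8 h; Celite; SiO2 (1% Et3N), diastereomers separated, excess 9 recovered
Reagents that add atoms: none
Why: Proposed new method: Ag2O oxidises both phenols to phenoxyl radicals, the sinapoyl radical can pair only through C8' (its 8–8' homo-dimerisation is retarded by two adjacent sultams) and does so with C5 of the guaiacyl radical held in excess, the sultam exposing one face of C8' and so fixing that centre, after which the rearomatised ring A phenol adds to quinone methide 10 anti to the acyl group to close the trans ring (C7' follows C8'); the closest known reaction type is the Ag2O- or peroxidase-mediated β-5 dehydrodimerisation of ferulic acid derivatives, including its diastereoselective version with chiral N-feruloyl auxiliaries, here extended to a hetero-coupling.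

Step 5
Reactants: 11 phenylcoumaran acyl sultam; 12 (S)-4-benzyl-3-(chloroacetyl)oxazolidin-2-one
Product: 13 ring B aryloxyacetyl imide of 11
Conditions: 12 (1.3 equiv), K2CO3 (1.5 equiv), NaI (0.1 equiv), acetone, rt
Reagents that add atoms: none
Why: Williamson etherification (SN2 at the activated α-halo imide carbon with in situ Finkelstein exchange) of the only free phenol; the ring stereocentres survive because enolisation of the α-branched acyl sultam is disfavoured by allylic 1,3-strain.

Step 6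
Reactants: 13 ring B aryloxyacetyl imide; 14 vanillin acetate
Product: 17 (2S,3R)-syn aldol adduct, via boron enolate 15 (not isolated), via boron aldolate 16 (not isolated)
Conditions: Bu2BOTf (1.2 equiv), iPr2NEt (1.4 equiv), CH2Cl2, −78 to 0 °C; 14 (1.3 equiv), −78 to 0 °C; pH 7 buffer, MeOH, 30% H2O2, 0 °C
Reagents that add atoms: none
Why: Evans glycolate aldol through the Z-boron enolate and a Zimmerman–Traxler chair, the (S)-benzyl group fixing C8'' in its final configuration and giving C7'' as R (syn, that is threo), while the hindered acyl sultam is not enolised.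

Step 7
Reactants: 17 (2S,3R)-syn aldol adduct
Product: 18 (2S,3S)-4-nitrobenzoate
Conditions: 4-nitrobenzoic acid (2 equiv), PPh3 (2 equiv), DIAD (2 equiv), THF, 0 °C to rt
Reagents that add atoms: 4-nitrobenzoic acid, O=C(O)c1ccc(cc1)[N+](=O)[O-]
Why: Mitsunobu reaction (SN2 on the alkoxyphosphonium ion) inverts C7'' from R to S and so turns the threo adduct into the erythro series, the 4-acetoxy group on ring C disfavouring benzylic ionisation.

Step 8
Reactants: 18 (2S,3S)-4-nitrobenzoate
Product: 20 target CID53356209, via acetal tetraol 19 (not isolated)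
Conditions: LiBH4 (10 equiv), MeOH (10 equiv), THF, 0 °C to rt; then 1 M HCl (aq) to pH 2, THF/H2O, 0 °C to rt, 30 min; NaHCO3
Reagents that add atoms: water, O
Why: borohydride reduction cleaves both N-acyl auxiliaries at the exocyclic carbonyl to CH2OH and both esters to the free phenol and C7'' alcohol, and the acidic work-up destroys excess hydride within seconds before it hydrolyses the electron-rich aryl dioxolane to the aldehyde over minutes, with no stereocentre touched.

**Compound list**

1 | (2R)-bornane-10,2-sultam, (1S)-(−)-2,10-camphorsultam (3aS,6R,7aR) | CC1(C)[C@@H]2CC[C@]13CS(=O)(=O)N[C@@H]3C2 | starting material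
2 | bromoacetyl bromide | BrCC(Br)=O | starting material
3 | sodium salt of sultam 1 | CC1(C)[C@@H]2CC[C@]13CS(=O)(=O)[N-][C@@H]3C2.[Na+] | intermediate
4 | N-(bromoacetyl)-(2R)-bornane-10,2-sultam | BrCC(=O)N1[C@@H]2C[C@H]3CC[C@]2(CS1(=O)=O)C3(C)C | intermediate
5 | N-(diethylphosphonoacetyl)-(2R)-bornane-10,2-sultam | CCOP(=O)(OCC)CC(=O)N1[C@@H]2C[C@H]3CC[C@]2(CS1(=O)=O)C3(C)C | intermediate
6 | syringaldehyde (4-hydroxy-3,5-dimethoxybenzaldehyde) | COc1cc(C=O)cc(OC)c1O | starting material
7 | N-[(E)-3-(4-hydroxy-3,5-dimethoxyphenyl)prop-2-enoyl]-(2R)-bornane-10,2-sultam | COc1cc(/C=C/C(=O)N2[C@@H]3C[C@H]4CC[C@]3(CS2(=O)=O)C4(C)C)cc(OC)c1O | intermediate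
8 | vanillin | COc1cc(C=O)ccc1O | starting material
9 | 4-(1,3-dioxolan-2-yl)-2-methoxyphenol (vanillin ethylene acetal) | COc1cc(C2OCCO2)ccc1O | intermediate
10 | (8'S)-quinone methide: ring B as 2,6-dimethoxy-4-alkylidenecyclohexadienone, C8' bearing the acyl sultam and the 2-hydroxy-3-methoxy-5-(1,3-dioxolan-2-yl)phenyl group | COC1=CC(=C[C@H](C(=O)N2[C@@H]3C[C@H]4CC[C@]3(CS2(=O)=O)C4(C)C)c2cc(C3OCCO3)cc(OC)c2O)C=C(OC)C1=O | intermediate
11 | N-[(2R,3R)-trans-2-(4-hydroxy-3,5-dimethoxyphenyl)-5-(1,3-dioxolan-2-yl)-7-methoxy-2,3-dihydrobenzofuran-3-carbonyl]-(2R)-bornane-10,2-sultam | COc1cc(cc(OC)c1O)[C@@H]1Oc2c(OC)cc(C3OCCO3)cc2[C@H]1C(=O)N1[C@@H]2C[C@H]3CC[C@]2(CS1(=O)=O)C3(C)C | intermediate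
12 | (S)-4-benzyl-3-(chloroacetyl)oxazolidin-2-one | O=C(CCl)N1[C@@H](Cc2ccccc2)COC1=O | starting material
13 | 11 with its ring B phenol etherified as O-CH2-C(=O)-[(S)-4-benzyl-2-oxooxazolidin-3-yl] | O=C(COc1c(OC)cc(cc1OC)[C@@H]1Oc2c(OC)cc(C3OCCO3)cc2[C@H]1C(=O)N1[C@@H]2C[C@H]3CC[C@]2(CS1(=O)=O)C3(C)C)N1[C@@H](Cc2ccccc2)COC1=O | intermediate
14 | vanillin acetate (4-formyl-2-methoxyphenyl acetate) | CC(=O)Oc1ccc(C=O)cc1OC | starting material
15 | Z-dibutylboron enolate of 13 | CCCCB(CCCC)O/C(=C\Oc1c(OC)cc(cc1OC)[C@@H]1Oc2c(OC)cc(C3OCCO3)cc2[C@H]1C(=O)N1[C@@H]2C[C@H]3CC[C@]2(CS1(=O)=O)C3(C)C)N1[C@@H](Cc2ccccc2)COC1=O | intermediate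
16 | dibutylboron aldolate of 17 | CC(=O)Oc1ccc(cc1OC)[C@@H](OB(CCCC)CCCC)[C@@H](C(=O)N1[C@@H](Cc2ccccc2)COC1=O)Oc1c(OC)cc(cc1OC)[C@@H]1Oc2c(OC)cc(C3OCCO3)cc2[C@H]1C(=O)N1[C@@H]2C[C@H]3CC[C@]2(CS1(=O)=O)C3(C)C | intermediate
17 | (2S,3R)-3-(4-acetoxy-3-methoxyphenyl)-3-hydroxy-2-aryloxypropanoyl imide (syn, threo; aryl = ring B of 11) | CC(=O)Oc1ccc(cc1OC)[C@@H](O)[C@@H](C(=O)N1[C@@H](Cc2ccccc2)COC1=O)Oc1c(OC)cc(cc1OC)[C@@H]1Oc2c(OC)cc(C3OCCO3)cc2[C@H]1C(=O)N1[C@@H]2C[C@H]3CC[C@]2(CS1(=O)=O)C3(C)C | intermediate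
18 | (2S,3S)-3-(4-acetoxy-3-methoxyphenyl)-3-(4-nitrobenzoyloxy)-2-aryloxypropanoyl imide (anti, erythro) | CC(=O)Oc1ccc(cc1OC)[C@H](OC(=O)c1ccc(cc1)[N+](=O)[O-])[C@@H](C(=O)N1[C@@H](Cc2ccccc2)COC1=O)Oc1c(OC)cc(cc1OC)[C@@H]1Oc2c(OC)cc(C3OCCO3)cc2[C@H]1C(=O)N1[C@@H]2C[C@H]3CC[C@]2(CS1(=O)=O)C3(C)C | intermediate
19 | ethylene acetal of the target: (7''S,8''R)-erythro glycerol chain, (2R,3S)-trans ring, 5-(1,3-dioxolan-2-yl) | COc1cc(ccc1O)[C@H](O)[C@@H](CO)Oc1c(OC)cc(cc1OC)[C@@H]1Oc2c(OC)cc(C3OCCO3)cc2[C@H]1CO | intermediate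
20 | CID53356209: (7''S,8''R)-erythro-guaiacylglycerol 8''-O-4' ether of (2R,3S)-2-(4-hydroxy-3,5-dimethoxyphenyl)-3-hydroxymethyl-7-methoxy-2,3-dihydrobenzofuran-5-carbaldehyde | COc1cc([C@H](O)[C@@H](CO)Oc2c(OC)cc([C@@H]3Oc4c(OC)cc(C=O)cc4[C@H]3CO)cc2OC)ccc1O | target

**Step count and risks**

Total steps: 8. Longest linear sequence: 7 (steps 1, 2, 4, 5, 6, 7, 8).

Most likely to fail:

Step 4. Hetero- versus homo-coupling, β-5 versus β-O-4 pairing, over-oxidation of the syringyl phenol of 11 and the facial selectivity are all unproven for this pair. The fallback sets out from sinapoyl sultam F9, made as in steps 1 and 2 from the camphorsultam antipode chosen for the (2R,3R) ring of F2, and comes back at 19. The phenol of F9 is silylated (TBSOTf, 2,6-lutidine, CH2Cl2) to silyl ether F1, so that only 9 can be oxidised. Oxidation of 9 in the presence of F1 (FeCl3 10 mol%, DDQ, toluene/CH2Cl2) then lets its phenoxyl radical add through C5 to C8' of the electron-rich enoyl sultam, and the resulting benzylic cation closes onto the phenol oxygen, giving phenylcoumaran silyl ether F2. TBAF/AcOH gives F10, which takes the place of 11 in steps 5–8. This replaces radical–radical pairing by a radical–alkene oxidative [3+2] cycloaddition and removes homo-coupling of the syringyl unit.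

Step 6. Bu2BOTf may ionise the electron-rich aryl dioxolane, and the crowded adduct may retro-aldolise on work-up. The fallback sets out from 11 and comes back at 19. 11 is alkylated under the step 5 conditions with the enantiomeric reagent (R)-4-benzyl-3-(chloroacetyl)oxazolidin-2-one to imide F3. A soft-enolisation aldol with 14 (MgCl2 20 mol%, Et3N, Me3SiCl, EtOAc, rt) then proceeds through the magnesium-chelated enolate, which reacts on the opposite enolate face and in the anti sense. This gives the erythro (2S,3S) adduct directly as anti-aldol silyl ether F4, without a boron Lewis acid and without the inversion step. The hydride part of the step 8 conditions converts F4 into 19.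

Step 7. The activated β-hydroxy imide can eliminate to the α-aryloxy enoyl imide or ionise at the benzylic carbon, eroding C7''. The fallback sets out from 17 and comes back at 20. 17 is taken through the step 8 conditions unchanged, giving threo acetal F5 and then threo aldehyde F6, the C7'' epimer of the target. Me3SiBr in CHCl3 converts F6 into benzylic bromide F7, and aqueous NaHCO3 gives quinone methide F8. Water addition (dioxane/water, pH 3), which favours erythro about 3:1 for 2,6-dimethoxyphenyl ethers, gives 20. It is separated from F6 by reversed-phase chromatography and F6 is recycled. C7'' is thus set by quinone methide hydration, as in lignification.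

**Further compounds**

F1 | step 4 | tert-butyldimethylsilyl ether of F9 (sultam stereochemistry not shown here or in F2, F9 and F10) | COc1cc(/C=C/C(=O)N2C3CC4CCC3(CS2(=O)=O)C4(C)C)cc(OC)c1O[Si](C)(C)C(C)(C)C
F2 | step 4 | tert-butyldimethylsilyl ether of F10 | COc1cc(cc(OC)c1O[Si](C)(C)C(C)(C)C)[C@@H]1Oc2c(OC)cc(C3OCCO3)cc2[C@H]1C(=O)N1C2CC3CCC2(CS1(=O)=O)C3(C)C
F3 | step 6 | analogue of 13 with the (R)-4-benzyloxazolidinone | O=C(COc1c(OC)cc(cc1OC)[C@@H]1Oc2c(OC)cc(C3OCCO3)cc2[C@H]1C(=O)N1[C@@H]2C[C@H]3CC[C@]2(CS1(=O)=O)C3(C)C)N1[C@H](Cc2ccccc2)COC1=O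
F4 | step 6 | (2S,3S)-anti aldol trimethylsilyl ether on the (R)-oxazolidinone | CC(=O)Oc1ccc(cc1OC)[C@H](O[Si](C)(C)C)[C@@H](C(=O)N1[C@H](Cc2ccccc2)COC1=O)Oc1c(OC)cc(cc1OC)[C@@H]1Oc2c(OC)cc(C3OCCO3)cc2[C@H]1C(=O)N1[C@@H]2C[C@H]3CC[C@]2(CS1(=O)=O)C3(C)C
F5 | step 7 | (7''R,8''R)-threo epimer of 19 | COc1cc(ccc1O)[C@@H](O)[C@@H](CO)Oc1c(OC)cc(cc1OC)[C@@H]1Oc2c(OC)cc(C3OCCO3)cc2[C@H]1CO
F6 | step 7 | (7''R,8''R)-threo epimer of 20 | COc1cc(ccc1O)[C@@H](O)[C@@H](CO)Oc1c(OC)cc(cc1OC)[C@@H]1Oc2c(OC)cc(C=O)cc2[C@H]1CO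
F7 | step 7 | C7'' benzylic bromide of F6 (both C7'' epimers) | COc1cc(ccc1O)C(Br)[C@@H](CO)Oc1c(OC)cc(cc1OC)[C@@H]1Oc2c(OC)cc(C=O)cc2[C@H]1CO
F8 | step 7 | ring C quinone methide with C8'' S | COC1=CC(=C[C@@H](CO)Oc2c(OC)cc(cc2OC)[C@@H]2Oc3c(OC)cc(C=O)cc3[C@H]2CO)C=CC1=O
F9 | step 4 | N-[(E)-sinapoyl]bornane-10,2-sultam (one enantiomer) | COc1cc(/C=C/C(=O)N2C3CC4CCC3(CS2(=O)=O)C4(C)C)cc(OC)c1O
F10 | step 4 | N-[(2R,3R)-trans-2-(4-hydroxy-3,5-dimethoxyphenyl)-5-(1,3-dioxolan-2-yl)-7-methoxy-2,3-dihydrobenzofuran-3-carbonyl]bornane-10,2-sultam (sultam as in F9) | COc1cc(cc(OC)c1O)[C@@H]1Oc2c(OC)cc(C3OCCO3)cc2[C@H]1C(=O)N1C2CC3CCC2(CS1(=O)=O)C3(C)C
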